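**Plan**

- Retrosynthesis: the two phenolic O–H bonds are masked as silyl ethers and the benzene ring is taken back one oxidation level to a 1,4-cyclohexadiene. That ring is cut at C1–C2 and C5–C6 (arene numbering: C1 bears the chain, C3 and C4 bear oxygen). The ester C–O bond is cut last.
- Enabling feature: the four contiguous ring carbons C2–C5, with oxygen on the inner pair C3/C4, are a symmetric 2,3-dioxygenated buta-1,3-diene. C1 and C6 are the two carbons of a terminal alkyne whose substituted end already carries the CH2CH2CO2C16H33 chain.
- Forward: the chain is joined first by esterifying pent-4-ynoic acid with 1-hexadecanol, and the diene is made in parallel from butane-2,3-dione. The only ring then arises in one cobalt-catalysed [4+2] step, followed by dehydrogenation to the arene and desilylation.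
- Stereochemistry: none has to be set; no stereocentre or stereogenic double bond occurs in the target or in any intermediate of the main route.

Key step: step 3

Remark: the target is achiral, so the requirement of a single enantiomer is met by constitution alone.

**Route**

Step 1
Reactants: 1 pent-4-ynoic acid; 2 1-hexadecanol
Product: 3 hexadecyl pent-4-ynoate
Conditions: DCC (1.1 equiv), DMAP (0.1 equiv), CH2Cl2, 0 °C → rt; filtration, chromatography
Reagents that add atoms: none
Why: Steglich esterification, in which the O-acylisourea is intercepted by DMAP as an acylpyridinium ion that acylates the primary alcohol under neutral conditions that leave the terminal alkyne untouched.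

Step 2
Reactants: 4 butane-2,3-dione
Product: 5 2,3-bis(trimethylsilyloxy)buta-1,3-diene
Conditions: TMSOTf (2.1 equiv), Et3N (2.5 equiv), Et2O, 0 °C → rt; decant from the ammonium salt, distil under reduced pressure, store cold under Ar
Reagents that add atoms: trimethylsilyl trifluoromethanesulfonate, C[Si](C)(C)OS(=O)(=O)C(F)(F)F
Why: Twofold soft enolisation (silyl triflate/amine silyl enol ether formation), in which each carbonyl oxygen is silylated and the adjacent methyl group deprotonated, should convert the 1,2-diketone into the bis(silyl enol ether), a known and distillable diene.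

Step 3
Reactants: 3 hexadecyl pent-4-ynoate; 5 2,3-bis(trimethylsilyloxy)buta-1,3-diene (1.5 equiv)
Product: 6 hexadecyl 3-[4,5-bis(trimethylsilyloxy)cyclohexa-1,4-dien-1-yl]propanoate
Conditions: CoBr2(dppe) (10 mol%), Zn dust (20 mol%), ZnI2 (10 mol%), CH2Cl2, rt, Ar, slow addition of 3; filtration through Et3N-deactivated silica (pentane)
Reagents that add atoms: none
Why: Zinc reduces the cobalt(II) precatalyst and ZnI2 opens a coordination site, so that a cationic cobalt(I)–dppe fragment binds the s-cis diene and the alkyne, couples them oxidatively to a seven-membered cobaltacycle (η3-allyl/vinyl cobalt(III)) and then closes the carbocycle by C–C reductive elimination, releasing the skipped diene and the catalyst. The closest known reaction type is the cobalt(I)-catalysed neutral Diels–Alder reaction of unactivated terminal alkynes with 2-silyloxy- and 2,3-dialkylbuta-1,3-dienes, which needs no electron-poor dienophile and tolerates a remote ester; the bis(silyloxy) diene is an extension within that class. The single ring is closed in an intermolecular formal [4+2] mode, the bonds C1–C2 and C5–C6 (arene numbering) both being made at the metal. No stereocentre is created. The step needs chemoselectivity for cross-cycloaddition over alkyne cyclotrimerisation and diene homo-coupling, which the chelating diphosphine, the excess of 5 and the slow addition of 3 should secure, and it needs the silyl enol ethers to survive, for which the zinc iodide loading is kept low and the medium strictly anhydrous. Regiochemistry cannot arise because the two ends of diene 5 are equivalent by its twofold symmetry.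

Step 4
Reactants: 6 hexadecyl 3-[4,5-bis(trimethylsilyloxy)cyclohexa-1,4-dien-1-yl]propanoate
Product: 7 hexadecyl 3-[3,4-bis(trimethylsilyloxy)phenyl]propanoate
Conditions: DDQ (1.0 equiv), PhMe, 0 °C → rt; filtration through Celite, concentration, used crude
Reagents that add atoms: none
Why: Quinone dehydrogenation, in which DDQ abstracts hydride from a doubly allylic ring CH2 to give a silyloxy-stabilised cyclohexadienyl cation that loses a proton, is driven by aromatisation and is the standard way to convert such 1,4-cyclohexadienes, including silyl enol ether ones, into arenes; one equivalent at low temperature should spare the benzylic chain.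

Step 5
Reactants: 7 hexadecyl 3-[3,4-bis(trimethylsilyloxy)phenyl]propanoate
Product: 8 hexadecyl 3-(3,4-dihydroxyphenyl)propanoate
Conditions: 1 M aq. HCl, THF (degassed), 0 °C → rt
Reagents that add atoms: none
Why: Acid-catalysed hydrolysis of aryl trimethylsilyl ethers, the most labile of silyl ethers, should free both phenols within minutes under conditions too mild to hydrolyse the hexadecyl ester, and the acidic medium protects the catechol from air oxidation.

**Compound list**

1 | pent-4-ynoic acid | C#CCCC(=O)O | starting material
2 | 1-hexadecanol | CCCCCCCCCCCCCCCCO | starting material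
3 | hexadecyl pent-4-ynoate | CCCCCCCCCCCCCCCCOC(=O)CCC#C | intermediate
4 | butane-2,3-dione | CC(=O)C(C)=O | starting material
5 | 2,3-bis(trimethylsilyloxy)buta-1,3-diene | C=C(O[Si](C)(C)C)C(=C)O[Si](C)(C)C | intermediate
6 | hexadecyl 3-[4,5-bis(trimethylsilyloxy)cyclohexa-1,4-dien-1-yl]propanoate | CCCCCCCCCCCCCCCCOC(=O)CCC1=CCC(O[Si](C)(C)C)=C(O[Si](C)(C)C)C1 | intermediate
7 | hexadecyl 3-[3,4-bis(trimethylsilyloxy)phenyl]propanoate | CCCCCCCCCCCCCCCCOC(=O)CCc1ccc(O[Si](C)(C)C)c(O[Si](C)(C)C)c1 | intermediate
8 | hexadecyl 3-(3,4-dihydroxyphenyl)propanoate | CCCCCCCCCCCCCCCCOC(=O)CCc1ccc(O)c(O)c1 | target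

**Step count**

Total: 5 steps. Longest linear sequence: 4 steps (1 or 2, then 3, 4, 5).

**Steps most likely to fail**

1. Step 3. The cycloaddition may stall because the doubly oxygenated diene is cleaved or oligomerised by the zinc Lewis acid, or because alkyne cyclotrimerisation outruns the cross-reaction.
Fallback: setting out from 3, the same cobalt conditions would be used with the established mono-oxygenated partner 2-(trimethylsilyloxy)buta-1,3-diene F1, made from but-3-en-2-one with TMSCl/Et3N. With the dppe catalyst this is expected to favour the 1,4-disubstituted adduct hexadecyl 3-[4-(trimethylsilyloxy)cyclohexa-1,4-dien-1-yl]propanoate F2. DDQ would aromatise it to hexadecyl 3-[4-(trimethylsilyloxy)phenyl]propanoate F3, and dilute HCl in THF would give the phenol hexadecyl 3-(4-hydroxyphenyl)propanoate F4. The missing C3 oxygen would then be introduced by ortho-oxygenation of the phenol with IBX (MeOH, −25 → 0 °C), the two ortho positions being equivalent. This gives the o-quinone hexadecyl 3-(3,4-dioxocyclohexa-1,5-dien-1-yl)propanoate F5, which is reduced in the same flask with aqueous Na2S2O4, and the route is rejoined at 8.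

2. Step 4. Electron transfer from the very electron-rich enediol bis(silyl ether) to DDQ may compete with hydride abstraction; this would lead to loss of silyl groups, over-oxidation of liberated catechol to quinone, and dehydrogenation of the benzylic chain.
Fallback: setting out from 6, the oxidation would be moved from the ring C–H bonds to the oxygen-bearing carbons. Bromine (1.0 equiv, CH2Cl2, −78 °C) should cleave the enediol bis(silyl ether) in the manner of the known bromine oxidation of acyloin bis(silyl ethers) to 1,2-diones. The product is hexadecyl 3-(4,5-dioxocyclohex-1-en-1-yl)propanoate F6, a non-aromatic tautomer of the catechol that should enolise on bicarbonate work-up or with a trace of Et3N. This bypasses 7 and comes back at 8.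

3. Step 2. The second enolisation may remain incomplete, the diketone may self-condense, and the moisture-sensitive diene may hydrolyse or polymerise during distillation.
Fallback: setting out from 4, silylation with TBSOTf/Et3N would give the sturdier, chromatographable 2,3-bis(tert-butyldimethylsilyloxy)buta-1,3-diene F7. Under the conditions of step 3 this would be combined with 3 to give hexadecyl 3-[4,5-bis(tert-butyldimethylsilyloxy)cyclohexa-1,4-dien-1-yl]propanoate F8. DDQ would aromatise it to hexadecyl 3-[3,4-bis(tert-butyldimethylsilyloxy)phenyl]propanoate F9, and TBAF buffered with AcOH (THF, 0 °C) would remove both silyl groups, returning to the route at 8.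

**Further compounds**

F1 | step 3 | 2-(trimethylsilyloxy)buta-1,3-diene | C=CC(=C)O[Si](C)(C)C
F2 | step 3 | hexadecyl 3-[4-(trimethylsilyloxy)cyclohexa-1,4-dien-1-yl]propanoate | CCCCCCCCCCCCCCCCOC(=O)CCC1=CCC(O[Si](C)(C)C)=CC1
F3 | step 3 | hexadecyl 3-[4-(trimethylsilyloxy)phenyl]propanoate | CCCCCCCCCCCCCCCCOC(=O)CCc1ccc(O[Si](C)(C)C)cc1
F4 | step 3 | hexadecyl 3-(4-hydroxyphenyl)propanoate | CCCCCCCCCCCCCCCCOC(=O)CCc1ccc(O)cc1
F5 | step 3 | hexadecyl 3-(3,4-dioxocyclohexa-1,5-dien-1-yl)propanoate | CCCCCCCCCCCCCCCCOC(=O)CCC1=CC(=O)C(=O)C=C1
F6 | step 4 | hexadecyl 3-(4,5-dioxocyclohex-1-en-1-yl)propanoate | CCCCCCCCCCCCCCCCOC(=O)CCC1=CCC(=O)C(=O)C1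
F7 | step 2 | 2,3-bis(tert-butyldimethylsilyloxy)buta-1,3-diene | C=C(O[Si](C)(C)C(C)(C)C)C(=C)O[Si](C)(C)C(C)(C)C
F8 | step 2 | hexadecyl 3-[4,5-bis(tert-butyldimethylsilyloxy)cyclohexa-1,4-dien-1-yl]propanoate | CCCCCCCCCCCCCCCCOC(=O)CCC1=CCC(O[Si](C)(C)C(C)(C)C)=C(O[Si](C)(C)C(C)(C)C)C1
F9 | step 2 | hexadecyl 3-[3,4-bis(tert-butyldimethylsilyloxy)phenyl]propanoate | CCCCCCCCCCCCCCCCOC(=O)CCc1ccc(O[Si](C)(C)C(C)(C)C)c(O[Si](C)(C)C(C)(C)C)c1
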